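## Retrosynthetic overview

1. Target 17 ⇐ tribromo diol 12 by threefold copper-catalysed exchange of C–Br for C–OMe; the bromines act as latent methoxy groups, so no protecting group is needed.
2. 12 ⇐ 1,3-diketone 9 by Noyori hydrogenation with RuCl2[(S)-binap], which sets both carbinol centres (3S,5S, anti) in one step.
3. 9 ⇐ methyl ketone 6 + methyl ester 8 by crossed Claisen condensation (C4–C5 bond).
4. Key disconnection: the two aryl–CH2 bonds (Ar–C1, Ar–C7), formed by adding aryl radicals from bromo-iodophenols 2 and 4 to but-3-en-2-one and methyl acrylate, with C–I cleaved selectively over C–Br.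
5. No ring is formed: ring A comes from 2-bromophenol and ring B from 4-iodophenol, each by one halogenation.

Assumption: the target is the (3S,5S) anti diol read from the SMILES; the heptane chain is numbered from the monomethoxy ring (ring A, C1) to the dimethoxy ring (ring B, C7).

## Route

Step 1
Reactants: 1 2-bromophenol
Product: 2 2-bromo-4-iodophenol
Conditions: NIS (1.0 equiv), TsOH·H2O (10 mol%), MeCN, 0 °C to rt
Reagents that add atoms: N-iodosuccinimide, O=C1CCC(=O)N1I
Why: Electrophilic aromatic iodination goes para to the hydroxyl group (one ortho site is blocked by bromine, the other is less reactive), installing the C–I bond that later serves as the radical precursor.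

Step 2
Reactants: 3 4-iodophenol
Product: 4 2,6-dibromo-4-iodophenol, via 2-bromo-4-iodophenol 2 (not isolated)
Conditions: NBS (2.1 equiv), i-Pr2NH (10 mol%), CH2Cl2, 0 °C to rt
Reagents that add atoms: N-bromosuccinimide, O=C1CCC(=O)N1Br
Why: Amine-catalysed ortho-selective electrophilic aromatic bromination of a para-blocked phenol brominates both ortho positions under conditions mild enough to leave the C–I bond in place.

Step 3
Reactants: 2 2-bromo-4-iodophenol; 5 but-3-en-2-one
Product: 6 4-(3-bromo-4-hydroxyphenyl)butan-2-one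
Conditions: fac-Ir(ppy)3 (1 mol%), Hantzsch ester (1.5 equiv), Bu3N (1.5 equiv), 5 (5 equiv), degassed MeCN, blue LEDs, rt
Reagents that add atoms: none
Why: Photoredox reductive Meerwein-type (Giese) hydroarylation: single-electron reduction cleaves only the weak C–I bond, the aryl radical adds to the terminal carbon of the enone, and the α-keto radical takes a hydrogen atom from the Hantzsch ester, leaving C–Br and the free phenol untouched.

Step 4
Reactants: 4 2,6-dibromo-4-iodophenol; 7 methyl acrylate
Product: 8 methyl 3-(3,5-dibromo-4-hydroxyphenyl)propanoate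
Conditions: fac-Ir(ppy)3 (1 mol%), Hantzsch ester (1.5 equiv), Bu3N (1.5 equiv), 7 (5 equiv), degassed MeCN, blue LEDs, rt
Reagents that add atoms: none
Why: The same photoredox Giese-type aryl radical conjugate addition, here to an acrylate; both C–Br bonds and the methyl ester are inert to the iodide-selective reduction.

Step 5
Reactants: 6 4-(3-bromo-4-hydroxyphenyl)butan-2-one; 8 methyl 3-(3,5-dibromo-4-hydroxyphenyl)propanoate
Product: 9 1-(3-bromo-4-hydroxyphenyl)-7-(3,5-dibromo-4-hydroxyphenyl)heptane-3,5-dione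
Conditions: KOt-Bu (4.5 equiv), THF, 0 °C to 40 °C; then aq HCl
Why: Crossed Claisen condensation: both phenols are first parked as inert phenoxides, the methyl-side enolate of 6 is acylated by ester 8 at the less hindered carbon, and deprotonation of the β-diketone drives the equilibrium.
Reagents that add atoms: none

Step 6
Reactants: 9 1-(3-bromo-4-hydroxyphenyl)-7-(3,5-dibromo-4-hydroxyphenyl)heptane-3,5-dione
Product: 12 (3S,5S)-1-(3-bromo-4-hydroxyphenyl)-7-(3,5-dibromo-4-hydroxyphenyl)heptane-3,5-diol, via ring-B-side hydroxy ketone 10 (not isolated), via ring-A-side hydroxy ketone 11 (not isolated)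
Conditions: RuCl2[(S)-binap] (1 mol%), H2 (70 atm), MeOH, 50 °C
Reagents that add atoms: none
Why: Noyori asymmetric hydrogenation of a β-diketone: the (S)-binap ruthenium catalyst reduces the first chelated carbonyl to the (S)-hydroxy ketone and then, in the matched second reduction, the other carbonyl, giving the anti (3S,5S) diol (both stereocentres are set here); aryl bromides and phenols are inert to this catalyst.

Step 7
Reactants: 12 (3S,5S)-1-(3-bromo-4-hydroxyphenyl)-7-(3,5-dibromo-4-hydroxyphenyl)heptane-3,5-diol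
Product: 17 (3S,5S)-1-(4-hydroxy-3-methoxyphenyl)-7-(4-hydroxy-3,5-dimethoxyphenyl)heptane-3,5-diol, via ring-A-methoxy dibromo diol 13 (not isolated), via ring-B-methoxy dibromo diol 14 (not isolated), via ring-B-bromo dimethoxy diol 15 (not isolated), via ring-A-bromo dimethoxy diol 16 (not isolated)
Conditions: NaOMe (15 equiv), CuBr (30 mol%), MeOH/DMF, 110 °C, sealed under argon; then aq HCl
Reagents that add atoms: sodium methoxide, C[O-].[Na+]
Why: Copper-catalysed Ullmann-type methoxylation of ortho-bromophenoxides (the established conversion of 4-alkyl-2,6-dibromophenols into syringyl ethers) replaces all three bromines; the carbinol centres have no epimerisable position and are not touched.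

## Compound list

1 | 2-bromophenol | Oc1ccccc1Br | starting material
2 | 2-bromo-4-iodophenol | Oc1ccc(I)cc1Br | intermediate
3 | 4-iodophenol | Oc1ccc(I)cc1 | starting material
4 | 2,6-dibromo-4-iodophenol | Oc1c(Br)cc(I)cc1Br | intermediate
5 | but-3-en-2-one | CC(=O)C=C | starting material
6 | 4-(3-bromo-4-hydroxyphenyl)butan-2-one | CC(=O)CCc1ccc(O)c(Br)c1 | intermediate
7 | methyl acrylate | COC(=O)C=C | starting material
8 | methyl 3-(3,5-dibromo-4-hydroxyphenyl)propanoate | COC(=O)CCc1cc(Br)c(O)c(Br)c1 | intermediate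
9 | 1-(3-bromo-4-hydroxyphenyl)-7-(3,5-dibromo-4-hydroxyphenyl)heptane-3,5-dione | Oc1ccc(CCC(=O)CC(=O)CCc2cc(Br)c(O)c(Br)c2)cc1Br | intermediate
10 | (5S)-1-(3-bromo-4-hydroxyphenyl)-7-(3,5-dibromo-4-hydroxyphenyl)-5-hydroxyheptan-3-one | Oc1ccc(CCC(=O)C[C@@H](O)CCc2cc(Br)c(O)c(Br)c2)cc1Br | intermediate
11 | (5S)-7-(3-bromo-4-hydroxyphenyl)-1-(3,5-dibromo-4-hydroxyphenyl)-5-hydroxyheptan-3-one | Oc1ccc(CC[C@H](O)CC(=O)CCc2cc(Br)c(O)c(Br)c2)cc1Br | intermediate
12 | (3S,5S)-1-(3-bromo-4-hydroxyphenyl)-7-(3,5-dibromo-4-hydroxyphenyl)heptane-3,5-diol | Oc1ccc(CC[C@H](O)C[C@@H](O)CCc2cc(Br)c(O)c(Br)c2)cc1Br | intermediate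
13 | (3S,5S)-1-(3,5-dibromo-4-hydroxyphenyl)-7-(4-hydroxy-3-methoxyphenyl)heptane-3,5-diol | COc1cc(CC[C@H](O)C[C@@H](O)CCc2cc(Br)c(O)c(Br)c2)ccc1O | intermediate
14 | (3S,5S)-1-(3-bromo-4-hydroxyphenyl)-7-(3-bromo-4-hydroxy-5-methoxyphenyl)heptane-3,5-diol | Oc1ccc(CC[C@H](O)C[C@@H](O)CCc2cc(Br)c(O)c(OC)c2)cc1Br | intermediate
15 | (3S,5S)-1-(3-bromo-4-hydroxy-5-methoxyphenyl)-7-(4-hydroxy-3-methoxyphenyl)heptane-3,5-diol | COc1cc(CC[C@H](O)C[C@@H](O)CCc2cc(Br)c(O)c(OC)c2)ccc1O | intermediate
16 | (3S,5S)-1-(3-bromo-4-hydroxyphenyl)-7-(4-hydroxy-3,5-dimethoxyphenyl)heptane-3,5-diol | Oc1ccc(CC[C@H](O)C[C@@H](O)CCc2cc(OC)c(O)c(OC)c2)cc1Br | intermediate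
17 | (3S,5S)-1-(4-hydroxy-3-methoxyphenyl)-7-(4-hydroxy-3,5-dimethoxyphenyl)heptane-3,5-diol (CNP0317264.1) | COc1cc(CC[C@H](O)C[C@@H](O)CCc2cc(OC)c(O)c(OC)c2)ccc1O | target

## Step count and risks

Total step count: 7. Longest linear sequence: 5 steps (1 → 2 → 6 → 9 → 12 → 17; the branch 3 → 4 → 8 → 9 → 12 → 17 is equally long).

Steps most likely to fail:

Step 3 (the same concern holds for step 4). The aryl radical may pick up a hydrogen atom from the Hantzsch ester before it adds, returning 2-bromophenol, or the enone may telomerise. The fallback sets out from 2 and reverses the polarity of the radical union. The nucleophilic 3-oxobutyl radical is released by photocatalytic oxidative ring-opening of 1-methylcyclopropan-1-ol (Ir[dF(CF3)ppy]2(dtbbpy)PF6, 2,4,6-collidine, blue LEDs). NiBr2(dtbbpy), which inserts into the C–I bond of 2 in preference to C–Br, couples it with the arene. This gives ketone 6 directly, so the route is rejoined at 6 and no new compound is made (F0).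

Step 5. The polyanionic phenoxide/enolate mixture may be poorly soluble, and ester 8 may self-condense or react sluggishly. The fallback sets out from 8, which is converted with MeNH(OMe)·HCl and i-PrMgCl (THF, −20 °C) into the Weinreb amide 3-(3,5-dibromo-4-hydroxyphenyl)-N-methoxy-N-methylpropanamide F1. The kinetic lithium dianion of 6 (LiN(i-Pr)2, 2.2 equiv, THF, −78 °C) is then acylated with the magnesium phenoxide of F1. The chelated adduct collapses only on acidic work-up, and the route is rejoined at 9.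

Step 7. Three Ullmann exchanges on one polar substrate may stall at 13–16 or give hydrodebrominated, methoxy-deficient analogues that are hard to separate. The fallback sets out from 6 and 8 and installs the methoxy groups before the chain is assembled, at the cost of one extra step:

- CuBr/NaOMe converts 6 into 4-(4-hydroxy-3-methoxyphenyl)butan-2-one F2.
- The same conditions convert 8, through methyl 3-(3-bromo-4-hydroxy-5-methoxyphenyl)propanoate F3, into methyl 3-(4-hydroxy-3,5-dimethoxyphenyl)propanoate F4.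
- Crossed Claisen condensation of F2 with F4 (KOt-Bu, THF) gives 1-(4-hydroxy-3-methoxyphenyl)-7-(4-hydroxy-3,5-dimethoxyphenyl)heptane-3,5-dione F5.
- Hydrogenation with RuCl2[(S)-binap] then passes through (5S)-5-hydroxy-1-(4-hydroxy-3-methoxyphenyl)-7-(4-hydroxy-3,5-dimethoxyphenyl)heptan-3-one F6 and (5S)-5-hydroxy-7-(4-hydroxy-3-methoxyphenyl)-1-(4-hydroxy-3,5-dimethoxyphenyl)heptan-3-one F7 and rejoins the route at the target 17.

Further compounds
F0 | step 3 | none | none
F1 | step 5 | 3-(3,5-dibromo-4-hydroxyphenyl)-N-methoxy-N-methylpropanamide | CON(C)C(=O)CCc1cc(Br)c(O)c(Br)c1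
F2 | step 7 | 4-(4-hydroxy-3-methoxyphenyl)butan-2-one | CC(=O)CCc1ccc(O)c(OC)c1
F3 | step 7 | methyl 3-(3-bromo-4-hydroxy-5-methoxyphenyl)propanoate | COC(=O)CCc1cc(Br)c(O)c(OC)c1
F4 | step 7 | methyl 3-(4-hydroxy-3,5-dimethoxyphenyl)propanoate | COC(=O)CCc1cc(OC)c(O)c(OC)c1
F5 | step 7 | 1-(4-hydroxy-3-methoxyphenyl)-7-(4-hydroxy-3,5-dimethoxyphenyl)heptane-3,5-dione | COc1cc(CCC(=O)CC(=O)CCc2cc(OC)c(O)c(OC)c2)ccc1O
F6 | step 7 | (5S)-5-hydroxy-1-(4-hydroxy-3-methoxyphenyl)-7-(4-hydroxy-3,5-dimethoxyphenyl)heptan-3-one | COc1cc(CCC(=O)C[C@@H](O)CCc2cc(OC)c(O)c(OC)c2)ccc1O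
F7 | step 7 | (5S)-5-hydroxy-7-(4-hydroxy-3-methoxyphenyl)-1-(4-hydroxy-3,5-dimethoxyphenyl)heptan-3-one | COc1cc(CC[C@H](O)CC(=O)CCc2cc(OC)c(O)c(OC)c2)ccc1O
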